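Ring A (3‑butanoyl‑2,4,6‑trihydroxyphenyl) is joined through one CH2 to ring B, a 2‑acetyl‑4,4‑dimethylcyclohexane‑1,3,5‑trione written as its dienol.
The O‑benzyl groups come off last; just before, the aryl–C(=O)Pr bond is made by Friedel–Crafts acylation at one of the two equivalent free carbons of ring A.
The plan rests on ring B: its acetyl‑bearing C2 lies between C1=O and C3=O, and C3 is bonded to the quaternary C4(CH3)2. Cutting C2–C3 makes C3 a methyl ester on the gem‑dimethyl carbon and C2 the central CH2 of an acetyl 1,3‑diketone, giving an open 2,2‑dimethyl‑3,5,7‑trioxo ester with the ArCH2 arm already on its C4.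
That chain comes from ArCH2CH2C(=O)C(CH3)2CO2Me (aryl‑propanoyl imidazolide plus methyl isobutyrate enolate) by C‑acylation at its only enolisable carbon with a ketal‑masked acetoacetyl unit, then unmasking.
Ring order: ring A is bought as phloroglucinaldehyde; ring B is the only ring built (step 7).

Key step: step 7

Remarks on the chemistry:
- The target has no stereocentre and no stereogenic double bond, so it is achiral and no stereocontrol is needed. Ring B is drawn as one of its rapidly interconverting enol tautomers.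
- C4 of 15 and 16 is a labile centre formed as the racemate and flattened in step 7.
- Metal enolates are treated as deprotonated forms of the numbered compounds and carry no numbers.

Step 1
Reactants: 1 2,4,6‑trihydroxybenzaldehyde; 2 benzyl bromide
Product: 3 2,4,6‑tris(benzyloxy)benzaldehyde
Conditions: BnBr (3.6 equiv), K2CO3 (4.5 equiv), DMF, 70 °C
Reagents that add atoms: benzyl bromide 2, BrCc1ccccc1
Why: Williamson O‑benzylation of the three phenoxides, in which the formyl group deactivates the ring carbons toward C‑benzylation and warm DMF overcomes the hydrogen‑bonded ortho hydroxyls.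

Step 2
Reactants: 3 2,4,6‑tris(benzyloxy)benzaldehyde; 4 Meldrum's acid
Product: 8 3‑[2,4,6‑tris(benzyloxy)phenyl]propanoic acid, via arylidene Meldrum's acid 5 (not isolated), via benzyl Meldrum's acid 6 (not isolated), via benzylmalonic acid 7 (not isolated)
Conditions: Meldrum's acid (1.2 equiv), HCO2H–Et3N (5:2), 95 °C
Reagents that add atoms: Meldrum's acid 4, CC1(C)OC(=O)CC(=O)O1
Why: Tandem Knoevenagel condensation, formate transfer reduction of the arylidene and hydrolysis–decarboxylation in triethylammonium formate should give the two‑carbon‑homologated acid without hydrogen gas, so the benzyl ethers stay on.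

Step 3
Reactants: 8 3‑[2,4,6‑tris(benzyloxy)phenyl]propanoic acid; 9 methyl isobutyrate
Product: 11 methyl 2,2‑dimethyl‑3‑oxo‑5‑[2,4,6‑tris(benzyloxy)phenyl]pentanoate, via acyl imidazolide 10 (not isolated)
Conditions: 8, CDI (1.1 equiv), THF, rt; added to 9 (3.5 equiv)/LDA (3.3 equiv), THF, −78 → 0 °C; aq. NH4Cl
Reagents that add atoms: methyl isobutyrate 9, COC(=O)C(C)C; 1,1'‑carbonyldiimidazole, O=C(n1ccnc1)n1ccnc1 (its imidazole is carried in 10 only)
Why: Crossed Claisen acylation of a preformed ester lithium enolate by an acyl imidazolide should build the quaternary β‑keto ester, with excess enolate absorbing the imidazole N–H and the α'‑protons of the product and CDI sparing the electron‑rich arene from oxalyl or thionyl chloride.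

Step 4
Reactants: 12 ethyl (2‑methyl‑1,3‑dioxolan‑2‑yl)acetate (fructone)
Product: 13 (2‑methyl‑1,3‑dioxolan‑2‑yl)acetic acid
Conditions: NaOH (1.2 equiv), EtOH–H2O, rt; then 1 M HCl to pH 3, 0 °C
Reagents that add atoms: sodium hydroxide, [Na+].[OH-]
Why: Saponification of an unhindered ethyl ester, the dioxolane being stable to base and to brief cold acidification.

Step 5
Reactants: 11 methyl 2,2‑dimethyl‑3‑oxo‑5‑[2,4,6‑tris(benzyloxy)phenyl]pentanoate; 13 (2‑methyl‑1,3‑dioxolan‑2‑yl)acetic acid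
Product: 15 methyl 2,2‑dimethyl‑6‑(2‑methyl‑1,3‑dioxolan‑2‑yl)‑3,5‑dioxo‑4‑[2,4,6‑tris(benzyloxy)benzyl]hexanoate, via ketal acyl imidazolide 14 (not isolated)
Conditions: 13 (1.4 equiv), CDI (1.4 equiv), THF, rt; 11, LiHMDS (2.6 equiv), THF, −78 °C; combined, −78 → −20 °C; aq. NH4Cl
Reagents that add atoms: (2‑methyl‑1,3‑dioxolan‑2‑yl)acetic acid 13, OC(=O)CC1(C)OCCO1; 1,1'‑carbonyldiimidazole, O=C(n1ccnc1)n1ccnc1 (its imidazole is carried in 14 only)
Why: Claisen‑type C‑acylation of a ketone lithium enolate by an acyl imidazolide should give the 1,3‑diketone, since C4 is the only enolisable carbon of 11, the ketal keeps the donor free of an acidic 1,3‑dicarbonyl CH2, and an amide base avoids alkoxide‑induced retro‑Claisen cleavage of the β‑keto ester.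

Step 6
Reactants: 15 methyl 2,2‑dimethyl‑6‑(2‑methyl‑1,3‑dioxolan‑2‑yl)‑3,5‑dioxo‑4‑[2,4,6‑tris(benzyloxy)benzyl]hexanoate
Product: 16 methyl 2,2‑dimethyl‑3,5,7‑trioxo‑4‑[2,4,6‑tris(benzyloxy)benzyl]octanoate
Conditions: 1 M aq. HCl–THF (1:4), rt, stopped at full conversion; used at once
Reagents that add atoms: water, O
Why: Acid‑catalysed hydrolysis of the dioxolane under dilute, cool conditions should free the C7 ketone while benzyl ethers and methyl ester survive and the 1,3,5‑triketone is not pushed to cyclodehydrate to a 4‑pyranone.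

Step 7
Reactants: 16 methyl 2,2‑dimethyl‑3,5,7‑trioxo‑4‑[2,4,6‑tris(benzyloxy)benzyl]octanoate
Product: 17 2‑acetyl‑3,5‑dihydroxy‑4,4‑dimethyl‑6‑[2,4,6‑tris(benzyloxy)benzyl]cyclohexa‑2,5‑dien‑1‑one
Conditions: NaH (3 equiv), THF, 0 → 55 °C; then 1 M HCl, 0 °C
Reagents that add atoms: none
Why: Sodium hydride removes a proton from C6, the CH2 between the C5 and C7 carbonyls, and this stabilised carbanion adds to the C1 ester carbonyl; loss of methoxide gives the 2‑acetyl trione, whose immediate deprotonation makes the closure irreversible in practice. The closest known reaction type is the Dieckmann‑type C‑acylation that converts 5,7‑dioxo esters into 2‑acylcyclohexane‑1,3‑diones and 2,2‑dimethyl‑3,5‑dioxo esters into filicinic‑ and syncarpic‑type triones. Ring B closes 6‑exo‑trig, assisted by the gem‑dimethyl group on C2; no stereocentre is formed and the labile C4 centre becomes sp2. The step needs bond formation from C6 and from no other carbon: attack from C4 would give a four‑membered ring and from C8 an eight‑membered one, and the aldol alternative (C8 onto C3) needs a C8 carbanion that hydride does not generate. O‑acylation to an enol lactone is reversible under the methoxide released, whereas the C‑acylated trione dianion is the thermodynamic sink. A non‑nucleophilic base is chosen so that no alkoxide is present at the start, which limits retro‑Claisen cleavage at the C3 ketone.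

Step 8
Reactants: 17 2‑acetyl‑3,5‑dihydroxy‑4,4‑dimethyl‑6‑[2,4,6‑tris(benzyloxy)benzyl]cyclohexa‑2,5‑dien‑1‑one; 18 butanoic acid
Product: 20 2‑acetyl‑6‑[3‑butanoyl‑2,4,6‑tris(benzyloxy)benzyl]‑3,5‑dihydroxy‑4,4‑dimethylcyclohexa‑2,5‑dien‑1‑one, via butanoic trifluoroacetic anhydride 19 (not isolated)
Conditions: 18 (3 equiv), TFAA (3 equiv), CH2Cl2, 0 °C; then 17, 0 °C → rt; then K2CO3, MeOH–H2O, 0 °C; 1 M HCl
Reagents that add atoms: butanoic acid 18, CCCC(O)=O; trifluoroacetic anhydride, O=C(OC(=O)C(F)(F)F)C(F)(F)F (carried in 19 only)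
Why: Friedel–Crafts acylation by a preformed acyl trifluoroacetate should occur at either of the two equivalent free carbons of the 1‑alkyl‑2,4,6‑trialkoxybenzene ring, and with the phenols still capped no ortho hydroxyl can cyclise onto ring B or open the methylene bridge, while enol esters formed on ring B are cleaved by the carbonate work‑up.

Step 9
Reactants: 20 2‑acetyl‑6‑[3‑butanoyl‑2,4,6‑tris(benzyloxy)benzyl]‑3,5‑dihydroxy‑4,4‑dimethylcyclohexa‑2,5‑dien‑1‑one
Product: 21 2‑acetyl‑6‑(3‑butanoyl‑2,4,6‑trihydroxybenzyl)‑3,5‑dihydroxy‑4,4‑dimethylcyclohexa‑2,5‑dien‑1‑one (target)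
Conditions: H2 (1 atm), 10% Pd/C, EtOAc, rt, stopped after uptake of 3 equiv
Reagents that add atoms: none
Why: Catalytic hydrogenolysis of the three aryl benzyl ethers under neutral conditions should release the target, the hydrogen‑bonded aryl ketone, the enolised trione and the methylene bridge not being reduced at 1 atm in ethyl acetate.

Compound list
1 | 2,4,6‑trihydroxybenzaldehyde | O=Cc1c(O)cc(O)cc1O | starting material
2 | benzyl bromide | BrCc1ccccc1 | starting material
3 | 2,4,6‑tris(benzyloxy)benzaldehyde | O=Cc1c(OCc2ccccc2)cc(OCc2ccccc2)cc1OCc1ccccc1 | intermediate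
4 | Meldrum's acid (2,2‑dimethyl‑1,3‑dioxane‑4,6‑dione) | CC1(C)OC(=O)CC(=O)O1 | starting material
5 | 5‑[2,4,6‑tris(benzyloxy)benzylidene]‑2,2‑dimethyl‑1,3‑dioxane‑4,6‑dione | CC1(C)OC(=O)C(=Cc2c(OCc3ccccc3)cc(OCc3ccccc3)cc2OCc2ccccc2)C(=O)O1 | intermediate (not isolated)
6 | 5‑[2,4,6‑tris(benzyloxy)benzyl]‑2,2‑dimethyl‑1,3‑dioxane‑4,6‑dione | CC1(C)OC(=O)C(Cc2c(OCc3ccccc3)cc(OCc3ccccc3)cc2OCc2ccccc2)C(=O)O1 | intermediate (not isolated)
7 | 2‑[2,4,6‑tris(benzyloxy)benzyl]propanedioic acid | OC(=O)C(Cc1c(OCc2ccccc2)cc(OCc2ccccc2)cc1OCc1ccccc1)C(O)=O | intermediate (not isolated)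
8 | 3‑[2,4,6‑tris(benzyloxy)phenyl]propanoic acid | OC(=O)CCc1c(OCc2ccccc2)cc(OCc2ccccc2)cc1OCc1ccccc1 | intermediate
9 | methyl isobutyrate | COC(=O)C(C)C | starting material
10 | 1‑{3‑[2,4,6‑tris(benzyloxy)phenyl]propanoyl}‑1H‑imidazole | O=C(CCc1c(OCc2ccccc2)cc(OCc2ccccc2)cc1OCc1ccccc1)n1ccnc1 | intermediate (not isolated)
11 | methyl 2,2‑dimethyl‑3‑oxo‑5‑[2,4,6‑tris(benzyloxy)phenyl]pentanoate | COC(=O)C(C)(C)C(=O)CCc1c(OCc2ccccc2)cc(OCc2ccccc2)cc1OCc1ccccc1 | intermediate
12 | ethyl (2‑methyl‑1,3‑dioxolan‑2‑yl)acetate | CCOC(=O)CC1(C)OCCO1 | starting material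
13 | (2‑methyl‑1,3‑dioxolan‑2‑yl)acetic acid | OC(=O)CC1(C)OCCO1 | intermediate
14 | 1‑[(2‑methyl‑1,3‑dioxolan‑2‑yl)acetyl]‑1H‑imidazole | CC1(CC(=O)n2ccnc2)OCCO1 | intermediate (not isolated)
15 | methyl 2,2‑dimethyl‑6‑(2‑methyl‑1,3‑dioxolan‑2‑yl)‑3,5‑dioxo‑4‑[2,4,6‑tris(benzyloxy)benzyl]hexanoate (racemic, labile C4) | COC(=O)C(C)(C)C(=O)C(Cc1c(OCc2ccccc2)cc(OCc2ccccc2)cc1OCc1ccccc1)C(=O)CC1(C)OCCO1 | intermediate
16 | methyl 2,2‑dimethyl‑3,5,7‑trioxo‑4‑[2,4,6‑tris(benzyloxy)benzyl]octanoate (racemic, labile C4) | COC(=O)C(C)(C)C(=O)C(Cc1c(OCc2ccccc2)cc(OCc2ccccc2)cc1OCc1ccccc1)C(=O)CC(C)=O | intermediate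
17 | 2‑acetyl‑3,5‑dihydroxy‑4,4‑dimethyl‑6‑[2,4,6‑tris(benzyloxy)benzyl]cyclohexa‑2,5‑dien‑1‑one | CC(=O)C1=C(O)C(C)(C)C(O)=C(Cc2c(OCc3ccccc3)cc(OCc3ccccc3)cc2OCc2ccccc2)C1=O | intermediate
18 | butanoic acid | CCCC(O)=O | starting material
19 | butanoic trifluoroacetic anhydride | CCCC(=O)OC(=O)C(F)(F)F | intermediate (not isolated)
20 | 2‑acetyl‑6‑[3‑butanoyl‑2,4,6‑tris(benzyloxy)benzyl]‑3,5‑dihydroxy‑4,4‑dimethylcyclohexa‑2,5‑dien‑1‑one | CCCC(=O)c1c(OCc2ccccc2)cc(OCc2ccccc2)c(CC2=C(O)C(C)(C)C(O)=C(C(C)=O)C2=O)c1OCc1ccccc1 | intermediate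
21 | 2‑acetyl‑6‑(3‑butanoyl‑2,4,6‑trihydroxybenzyl)‑3,5‑dihydroxy‑4,4‑dimethylcyclohexa‑2,5‑dien‑1‑one | CCCC(=O)c1c(O)cc(O)c(CC2=C(O)C(C)(C)C(O)=C(C(C)=O)C2=O)c1O | target

Total step count: 9. Longest linear sequence: 8 (steps 1, 2, 3, 5, 6, 7, 8, 9).

Steps most likely to fail

Step 7. The stabilised C6 enolate may add too slowly to the hindered ester, so that retro‑Claisen fragmentation at C3 or other base‑induced condensations overtake ring closure. The fallback closes ring B with a simple ketone enolate and adds the acetyl group afterwards. It sets out from 11, whose lithium enolate (LiHMDS, THF, −78 °C) would be C‑acetylated with N‑acetylimidazole to methyl 4‑acetyl‑2,2‑dimethyl‑3‑oxo‑5‑[2,4,6‑tris(benzyloxy)phenyl]pentanoate F1. Its dianion (LDA, 2.2 equiv, THF, −78 → 0 °C) should close through the terminal methyl carbanion onto the ester to 4,4‑dimethyl‑6‑[2,4,6‑tris(benzyloxy)benzyl]cyclohexane‑1,3,5‑trione F2. O‑acetylation (AcCl, Et3N) followed by DMAP‑mediated O→C acyl migration to the free CH2 position would return the route at 17.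

Step 6. Acid may drive cyclodehydration of the liberated triketone to a 4‑pyranone faster than the β‑keto dioxolane hydrolyses, or hydrolysis may stall. The fallback avoids any masked ketone and any acid. It sets out from 11, whose lithium enolate would be acetoacetylated with the preformed lithium enolate of N‑methoxy‑N‑methyl‑3‑oxobutanamide F3 (THF, −78 → 0 °C). F3 would be made from 2,2,6‑trimethyl‑4H‑1,3‑dioxin‑4‑one and N,O‑dimethylhydroxylamine in refluxing toluene, and its amide carbonyl is expected to stay an acylating site after enolisation. Near‑neutral aqueous work‑up would return the route at 16.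

Step 8. Attack at a ring carbon flanked by two benzyloxy groups may be slow, and the trifluoroacetic acid released may start benzyl loss or benzyl migration before acylation is complete. The fallback reverses the order of the last two operations. It sets out from 17, which would be hydrogenolysed (H2, Pd/C, EtOAc–MeOH, rt) to 2‑acetyl‑3,5‑dihydroxy‑4,4‑dimethyl‑6‑(2,4,6‑trihydroxybenzyl)cyclohexa‑2,5‑dien‑1‑one F4. The free, unhindered phloroglucinol ring would then be acylated with butanoic acid in BF3·OEt2 at 50–60 °C (aqueous NaOAc work‑up), returning the route at 21.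

Further compounds
F1 | step 7 | methyl 4‑acetyl‑2,2‑dimethyl‑3‑oxo‑5‑[2,4,6‑tris(benzyloxy)phenyl]pentanoate | COC(=O)C(C)(C)C(=O)C(Cc1c(OCc2ccccc2)cc(OCc2ccccc2)cc1OCc1ccccc1)C(C)=O
F2 | step 7 | 4,4‑dimethyl‑6‑[2,4,6‑tris(benzyloxy)benzyl]cyclohexane‑1,3,5‑trione | CC1(C)C(=O)CC(=O)C(Cc2c(OCc3ccccc3)cc(OCc3ccccc3)cc2OCc2ccccc2)C1=O
F3 | step 6 | N‑methoxy‑N‑methyl‑3‑oxobutanamide | CON(C)C(=O)CC(C)=O
F4 | step 8 | 2‑acetyl‑3,5‑dihydroxy‑4,4‑dimethyl‑6‑(2,4,6‑trihydroxybenzyl)cyclohexa‑2,5‑dien‑1‑one | CC(=O)C1=C(O)C(C)(C)C(O)=C(Cc2c(O)cc(O)cc2O)C1=O
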